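**Retrosynthetic overview**
1. The triene is cut at C2'–C3' (Stille) into ring A vinyl iodide 18 and dienylstannane 27, which carries ring B (made from cyclopentane-1,3-dione); the iodovinyl group of 18 comes from a formyl group on C4 (Takai).
2. Enabling feature: once C1' is a formyl group, C4 of ring A (the quaternary carbinol carbon) carries two aldehyde-level carbons, C5 and C1'. C5–C4(O)–C1' is therefore a 2-silyloxymalonaldehyde (nucleophilic central carbon, two enantiotopic CHO groups), and C6–C1(=O)–C2(N)=C3 is an N-acylaminoacetone-derived enaminone (electrophilic C3, nucleophilic C6 methyl).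
3. Ring A, the only ring that is built, is closed in one flask from enaminone 11 and dialdehyde 14: C3–C4 by vinylogous substitution, then C5–C6 by a proline-catalysed desymmetrising aldol that sets C4 and C5 together and funnels the E/Z mixture of the open-chain enamide.
4. The acyl chain (R-stereocentre by Evans methylation, E-alkene by Wittig) is joined to aminoacetone before the annulation, so no nitrogen has to be introduced on the ring.

Key step: step 10

Assumption (chemistry): the sense of induction of proline in step 10 is taken over from the Hajos–Parrish cyclisation, which is why (R)-proline is specified. Ring A is numbered C1 (ketone), C2 (N-bearing), C3 (=CH), C4 (quaternary carbinol), C5 (CHOH), C6 (CH2); C1' is the first triene carbon.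

**Route**

Step 1
Reactants: 1 (R)-4-benzyloxazolidin-2-one; 2 hexanoyl chloride
Product: 3 (R)-4-benzyl-3-hexanoyloxazolidin-2-one
Conditions: n-BuLi, THF, −78 °C; then 2, −78 → 0 °C
Reagents that add atoms: none
Why: N-acylation of the lithiated oxazolidinone by the acid chloride is a standard imide formation and installs the Evans auxiliary.

Step 2
Reactants: 3 (R)-4-benzyl-3-hexanoyloxazolidin-2-one
Product: 4 (R)-4-benzyl-3-[(R)-2-methylhexanoyl]oxazolidin-2-one
Conditions: NaN(SiMe3)2, THF, −78 °C; MeI, −78 → −40 °C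
Reagents that add atoms: iodomethane, CI
Why: Evans asymmetric alkylation, in which the chelated (Z)-sodium enolate should be methylated on the face opposite the benzyl group, so that the (R)-auxiliary sets the (R)-configured methyl-bearing carbon.

Step 3
Reactants: 4 (R)-4-benzyl-3-[(R)-2-methylhexanoyl]oxazolidin-2-one
Product: 5 (R)-2-methylhexan-1-ol
Conditions: LiBH4, MeOH (1.1 equiv), Et2O, 0 °C
Reagents that add atoms: none
Why: Reductive cleavage of the Evans imide with LiBH4 should give the primary alcohol without touching the α-stereocentre and return the auxiliary.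

Step 4
Reactants: 5 (R)-2-methylhexan-1-ol
Product: 7 ethyl (2E,4R)-2,4-dimethyloct-2-enoate, via (R)-2-methylhexanal 6 (not isolated)
Conditions: Dess–Martin periodinane, Ph3P=C(CH3)CO2Et, CH2Cl2, rt
Reagents that add atoms: ethyl 2-(triphenylphosphoranylidene)propanoate, CCOC(=O)C(C)=P(c1ccccc1)(c1ccccc1)c1ccccc1
Why: One-pot Dess–Martin oxidation/Wittig olefination avoids isolating the epimerisable α-branched aldehyde, and the stabilised ylide should give the (E)-trisubstituted enoate.

Step 5
Reactants: 7 ethyl (2E,4R)-2,4-dimethyloct-2-enoate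
Product: 8 (2E,4R)-2,4-dimethyloct-2-enoic acid
Conditions: LiOH·H2O, THF/MeOH/H2O, 40 °C; then 1 M HCl
Reagents that add atoms: lithium hydroxide, [Li+].[OH-]
Why: Ester saponification, under which the γ-stereocentre is not acidic and the alkene geometry should be kept.

Step 6
Reactants: 8 (2E,4R)-2,4-dimethyloct-2-enoic acid; 9 aminoacetone hydrochloride
Product: 10 (2E,4R)-2,4-dimethyl-N-(2-oxopropyl)oct-2-enamide
Conditions: EDC·HCl, HOBt (cat.), N-methylmorpholine, CH2Cl2, 0 °C → rt
Reagents that add atoms: none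
Why: Carbodiimide amide coupling in which the aminoketone is freed from its hydrochloride only in the presence of the active ester, so that acylation should outrun self-condensation.

Step 7
Reactants: 10 (2E,4R)-2,4-dimethyl-N-(2-oxopropyl)oct-2-enamide
Product: 11 (2E,4R)-N-[(1Z)-1-(dimethylamino)-3-oxobut-1-en-2-yl]-2,4-dimethyloct-2-enamide
Conditions: Me2NCH(OMe)2 (1.5 equiv), toluene, 80 °C
Reagents that add atoms: N,N-dimethylformamide dimethyl acetal, COC(OC)N(C)C
Why: Enaminone formation by condensation of the amide acetal with the doubly activated N–CH2–C(=O) methylene, which is far more acidic than the methyl group and should react selectively, as known for N-acylaminoacetones.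

Step 8
Reactants: 12 penta-1,4-dien-3-ol
Product: 13 tert-butyl(dimethyl)(penta-1,4-dien-3-yloxy)silane
Conditions: TBSCl, imidazole, DMF, rt
Reagents that add atoms: tert-butyl(chloro)dimethylsilane, CC(C)(C)[Si](C)(C)Cl
Why: Standard silylation of a secondary alcohol with TBSCl/imidazole.

Step 9
Reactants: 13 tert-butyl(dimethyl)(penta-1,4-dien-3-yloxy)silane
Product: 14 2-{[tert-butyl(dimethyl)silyl]oxy}propanedial
Conditions: O3, CH2Cl2, −78 °C; then Me2S, −78 °C → rt
Reagents that add atoms: ozone, [O-][O+]=O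
Why: Double ozonolysis with reductive work-up should cut both vinyl groups to formyl groups while the silyl ether is inert to ozone, and the enolised dialdehyde is used crude after removal of volatiles.

Step 10
Reactants: 11 (2E,4R)-N-[(1Z)-1-(dimethylamino)-3-oxobut-1-en-2-yl]-2,4-dimethyloct-2-enamide; 14 2-{[tert-butyl(dimethyl)silyl]oxy}propanedial
Product: 16 (2E,4R)-N-[(3S,4R)-3-{[tert-butyl(dimethyl)silyl]oxy}-3-formyl-4-hydroxy-6-oxocyclohex-1-en-1-yl]-2,4-dimethyloct-2-enamide, via open-chain dialdehyde 15 (not isolated)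
Conditions: TsOH·H2O (1.0 equiv), MeCN, 40 °C; then (R)-proline (0.3 equiv), DMSO, rt, same flask
Reagents that add atoms: none
Why: Proposed new method: TsOH protonates enaminone 11 to a vinylogous iminium ion that is attacked at C3 by the central carbon of enolised 14, and loss of Me2NH (held as its sulfonate salt, so that it cannot act as an achiral enamine catalyst) gives open-chain enamide 15 with C3–C4 in place, after which (R)-proline forms the enamine of the methyl ketone and C6 adds to one of the two diastereotopic formyl groups to form C5–C6 and close ring A. The closest known reactions are the acid-mediated replacement of the dimethylamino group of 2-acylamino-3-(dimethylamino)enones by 1,3-dicarbonyl carbon nucleophiles and the proline-catalysed Hajos–Parrish aldol desymmetrisation of 2,2-disubstituted 1,3-diones, joined here as a Robinson-type substitution/aldol annulation. Ring A closes in the 6-(enolendo)-exo-trig mode. C4 and C5 are both set in the aldol under catalyst control: in the accepted enamine transition state (anti enamine, carboxylic acid hydrogen-bonded to the pseudo-axial acceptor oxygen) the bulky polar OTBS group should lie anti to the forming bond (polar Felkin–Anh), which puts the new hydroxyl cis to OTBS, and since (S)-proline gives the (3aS,7aS) Hajos–Parrish ketol, (R)-proline should select the formyl group that leads to the (3S,4R) product. The step needs carbon rather than oxygen attack of the malonaldehyde, which its C2 being the soft centre of a vinylogous acid should secure, and it needs ring closure from only one enamide isomer, so the E/Z mixture of 15 is funnelled by reversible amine addition at C3 (Curtin–Hammett) because only the isomer with the acetyl group cis to C4 can reach a formyl group. The formyl group that is left is the carbon from which the triene is grown.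

Step 11
Reactants: 16 (2E,4R)-N-[(3S,4R)-3-{[tert-butyl(dimethyl)silyl]oxy}-3-formyl-4-hydroxy-6-oxocyclohex-1-en-1-yl]-2,4-dimethyloct-2-enamide
Product: 17 (2E,4R)-N-[(3R,4R)-3-{[tert-butyl(dimethyl)silyl]oxy}-4-hydroxy-3-[(E)-2-iodoethenyl]-6-oxocyclohex-1-en-1-yl]-2,4-dimethyloct-2-enamide
Conditions: CrCl2 (8 equiv), CHI3 (3 equiv), THF, 0 °C → rt
Reagents that add atoms: iodoform, IC(I)I
Why: Takai olefination, in which the geminal dichromium species from CHI3 and divalent chromium should add to the aldehyde in preference to the ketone and eliminate to the (E)-vinyl iodide.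

Step 12
Reactants: 17 (2E,4R)-N-[(3R,4R)-3-{[tert-butyl(dimethyl)silyl]oxy}-4-hydroxy-3-[(E)-2-iodoethenyl]-6-oxocyclohex-1-en-1-yl]-2,4-dimethyloct-2-enamide
Product: 18 (2E,4R)-N-[(3R,4R)-3,4-dihydroxy-3-[(E)-2-iodoethenyl]-6-oxocyclohex-1-en-1-yl]-2,4-dimethyloct-2-enamide
Conditions: HF·pyridine, pyridine, THF, 0 °C → rt
Reagents that add atoms: none
Why: Fluoride-mediated cleavage of the tertiary TBS ether with buffered HF·pyridine should leave the vinyl iodide, the β-hydroxy ketone and the enamide intact.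

Step 13
Reactants: 19 prop-2-yn-1-ol
Product: 20 (2E)-3-(tributylstannyl)prop-2-en-1-ol
Conditions: Bu3SnH, AIBN (cat.), neat, 80 °C
Reagents that add atoms: tributyltin hydride, CCCC[SnH](CCCC)CCCC
Why: Radical hydrostannation of the terminal alkyne, in which reversible stannyl radical addition should equilibrate the adducts to the (E)-β-stannyl allylic alcohol.

Step 14
Reactants: 20 (2E)-3-(tributylstannyl)prop-2-en-1-ol
Product: 21 (2E)-3-(tributylstannyl)prop-2-enal
Conditions: MnO2, CH2Cl2, rt
Reagents that add atoms: none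
Why: MnO2 oxidation is selective for the allylic alcohol and neutral, so the vinyl–tin bond should survive.

Step 15
Reactants: 21 (2E)-3-(tributylstannyl)prop-2-enal
Product: 22 ethyl (2E,4E)-5-(tributylstannyl)penta-2,4-dienoate
Conditions: (EtO)2P(O)CH2CO2Et, NaH, THF, 0 °C → rt
Reagents that add atoms: triethyl phosphonoacetate, CCOC(=O)CP(=O)(OCC)OCC
Why: Horner–Wadsworth–Emmons olefination should give the new double bond with (E) geometry and keep the geometry of the stannyl alkene.

Step 16
Reactants: 22 ethyl (2E,4E)-5-(tributylstannyl)penta-2,4-dienoate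
Product: 23 (2E,4E)-5-(tributylstannyl)penta-2,4-dienoic acid
Conditions: LiOH·H2O, THF/MeOH/H2O, rt; then 0.5 M HCl to pH 4, 0 °C
Reagents that add atoms: lithium hydroxide, [Li+].[OH-]
Why: Mild saponification, with acidification only to pH 4 so that the acid-labile vinylstannane should not be protodestannylated.

Step 17
Reactants: 24 cyclopentane-1,3-dione
Product: 25 2-(hydroxyimino)cyclopentane-1,3-dione
Conditions: NaNO2, 2 M HCl, H2O, 0 °C
Reagents that add atoms: sodium nitrite, [Na+].[O-]N=O
Why: Nitrosation of the enolised 1,3-dione at its central carbon should give the 2-oxime.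

Step 18
Reactants: 25 2-(hydroxyimino)cyclopentane-1,3-dione
Product: 26 2-amino-3-hydroxycyclopent-2-en-1-one hydrochloride
Conditions: H2 (1 atm), Pd/C (10%), HCl (1.1 equiv), EtOH, rt
Reagents that add atoms: hydrogen chloride, Cl
Why: Catalytic hydrogenation of the oxime in the presence of HCl should give the self-condensing aminodione as its stable hydrochloride.

Step 19
Reactants: 23 (2E,4E)-5-(tributylstannyl)penta-2,4-dienoic acid; 26 2-amino-3-hydroxycyclopent-2-en-1-one hydrochloride
Product: 27 (2E,4E)-N-(2-hydroxy-5-oxocyclopent-1-en-1-yl)-5-(tributylstannyl)penta-2,4-dienamide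
Conditions: EDC·HCl, HOBt, N-methylmorpholine, DMF, 0 °C → rt
Reagents that add atoms: none
Why: Carbodiimide amide coupling under near-neutral conditions should acylate the amine nitrogen and spare the vinylstannane.

Step 20
Reactants: 18 (2E,4R)-N-[(3R,4R)-3,4-dihydroxy-3-[(E)-2-iodoethenyl]-6-oxocyclohex-1-en-1-yl]-2,4-dimethyloct-2-enamide; 27 (2E,4E)-N-(2-hydroxy-5-oxocyclopent-1-en-1-yl)-5-(tributylstannyl)penta-2,4-dienamide
Product: 28 (2E,4R)-N-[(3S,4R)-3,4-dihydroxy-3-[(1E,3E,5E)-7-[(2-hydroxy-5-oxocyclopent-1-en-1-yl)amino]-7-oxohepta-1,3,5-trien-1-yl]-6-oxocyclohex-1-en-1-yl]-2,4-dimethyloct-2-enamide (CNP0154433.2)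
Conditions: Pd2(dba)3 (5 mol %), AsPh3 (20 mol %), NMP, rt, dark
Reagents that add atoms: none
Why: Stille cross-coupling on zerovalent palladium should join the vinyl iodide and the dienylstannane with retention of all alkene geometries under neutral conditions that free hydroxyl, enol and amide groups tolerate.

**Compound list**
1 | (R)-4-benzyloxazolidin-2-one | O=C1N[C@H](Cc2ccccc2)CO1 | starting material
2 | hexanoyl chloride | CCCCCC(Cl)=O | starting material
3 | (R)-4-benzyl-3-hexanoyloxazolidin-2-one | CCCCCC(=O)N1[C@H](Cc2ccccc2)COC1=O | intermediate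
4 | (R)-4-benzyl-3-[(R)-2-methylhexanoyl]oxazolidin-2-one | CCCC[C@@H](C)C(=O)N1[C@H](Cc2ccccc2)COC1=O | intermediate
5 | (R)-2-methylhexan-1-ol | CCCC[C@@H](C)CO | intermediate
6 | (R)-2-methylhexanal | CCCC[C@@H](C)C=O | intermediate (not isolated)
7 | ethyl (2E,4R)-2,4-dimethyloct-2-enoate | CCCC[C@@H](C)/C=C(\C)C(=O)OCC | intermediate
8 | (2E,4R)-2,4-dimethyloct-2-enoic acid | CCCC[C@@H](C)/C=C(\C)C(=O)O | intermediate
9 | aminoacetone hydrochloride (1-aminopropan-2-one hydrochloride) | CC(=O)CN.Cl | starting material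
10 | (2E,4R)-2,4-dimethyl-N-(2-oxopropyl)oct-2-enamide | CCCC[C@@H](C)/C=C(\C)C(=O)NCC(C)=O | intermediate
11 | (2E,4R)-N-[(1Z)-1-(dimethylamino)-3-oxobut-1-en-2-yl]-2,4-dimethyloct-2-enamide | CCCC[C@@H](C)/C=C(\C)C(=O)N/C(=C\N(C)C)C(C)=O | intermediate
12 | penta-1,4-dien-3-ol | C=CC(O)C=C | starting material
13 | tert-butyl(dimethyl)(penta-1,4-dien-3-yloxy)silane | C=CC(O[Si](C)(C)C(C)(C)C)C=C | intermediate
14 | 2-{[tert-butyl(dimethyl)silyl]oxy}propanedial (enolised in solution) | CC(C)(C)[Si](C)(C)OC(C=O)C=O | intermediate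
15 | (2E,4R)-N-[5-{[tert-butyl(dimethyl)silyl]oxy}-5-formyl-2,6-dioxohex-3-en-3-yl]-2,4-dimethyloct-2-enamide (E/Z mixture at the enamide double bond) | CCCC[C@@H](C)/C=C(\C)C(=O)NC(=CC(O[Si](C)(C)C(C)(C)C)(C=O)C=O)C(C)=O | intermediate (not isolated)
16 | (2E,4R)-N-[(3S,4R)-3-{[tert-butyl(dimethyl)silyl]oxy}-3-formyl-4-hydroxy-6-oxocyclohex-1-en-1-yl]-2,4-dimethyloct-2-enamide | CCCC[C@@H](C)/C=C(\C)C(=O)NC1=C[C@@](O[Si](C)(C)C(C)(C)C)(C=O)[C@H](O)CC1=O | intermediate
17 | (2E,4R)-N-[(3R,4R)-3-{[tert-butyl(dimethyl)silyl]oxy}-4-hydroxy-3-[(E)-2-iodoethenyl]-6-oxocyclohex-1-en-1-yl]-2,4-dimethyloct-2-enamide | CCCC[C@@H](C)/C=C(\C)C(=O)NC1=C[C@@](O[Si](C)(C)C(C)(C)C)(/C=C/I)[C@H](O)CC1=O | intermediate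
18 | (2E,4R)-N-[(3R,4R)-3,4-dihydroxy-3-[(E)-2-iodoethenyl]-6-oxocyclohex-1-en-1-yl]-2,4-dimethyloct-2-enamide | CCCC[C@@H](C)/C=C(\C)C(=O)NC1=C[C@@](O)(/C=C/I)[C@H](O)CC1=O | intermediate
19 | prop-2-yn-1-ol | C#CCO | starting material
20 | (2E)-3-(tributylstannyl)prop-2-en-1-ol | CCCC[Sn](CCCC)(CCCC)/C=C/CO | intermediate
21 | (2E)-3-(tributylstannyl)prop-2-enal | CCCC[Sn](CCCC)(CCCC)/C=C/C=O | intermediate
22 | ethyl (2E,4E)-5-(tributylstannyl)penta-2,4-dienoate | CCCC[Sn](CCCC)(CCCC)/C=C/C=C/C(=O)OCC | intermediate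
23 | (2E,4E)-5-(tributylstannyl)penta-2,4-dienoic acid | CCCC[Sn](CCCC)(CCCC)/C=C/C=C/C(=O)O | intermediate
24 | cyclopentane-1,3-dione | O=C1CCC(=O)C1 | starting material
25 | 2-(hydroxyimino)cyclopentane-1,3-dione | ON=C1C(=O)CCC1=O | intermediate
26 | 2-amino-3-hydroxycyclopent-2-en-1-one hydrochloride | NC1=C(O)CCC1=O.Cl | intermediate
27 | (2E,4E)-N-(2-hydroxy-5-oxocyclopent-1-en-1-yl)-5-(tributylstannyl)penta-2,4-dienamide | CCCC[Sn](CCCC)(CCCC)/C=C/C=C/C(=O)NC1=C(O)CCC1=O | intermediate
28 | (2E,4R)-N-[(3S,4R)-3,4-dihydroxy-3-[(1E,3E,5E)-7-[(2-hydroxy-5-oxocyclopent-1-en-1-yl)amino]-7-oxohepta-1,3,5-trien-1-yl]-6-oxocyclohex-1-en-1-yl]-2,4-dimethyloct-2-enamide | CCCC[C@@H](C)/C=C(\C)C(=O)NC1=C[C@@](O)(/C=C/C=C/C=C/C(=O)NC2=C(O)CCC2=O)[C@H](O)CC1=O | target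

**Step count and risks**
Total steps: 20. Longest linear sequence: 11 steps (steps 1–7, 10, 11, 12, 20).

Steps most likely to fail:

Step 10 (proposed new method). The carbon–carbon substitution at C3 may stall or revert. The 2,2-disubstituted malonaldehyde may lose a formyl group to the amine. E/Z equilibration of 15 may be too slow. Selection between the diastereotopic formyl groups, or between cis and trans diol, may be poor. The fallback uses only known reaction types and no annulation; it sets out from acid 8 and comes back at 18. Acid 8 is coupled with commercial 2,5-dimethoxyaniline (EDC·HCl, DMAP, CH2Cl2) to give (2E,4R)-N-(2,5-dimethoxyphenyl)-2,4-dimethyloct-2-enamide F1. Oxidation with PhI(OAc)2 in MeOH should give the quinone monoketal F2. Nucleophilic epoxidation of the enone double bond that carries no nitrogen (t-BuOOH, NaOH, toluene/water, N-benzyl cinchona alkaloid ammonium phase-transfer catalyst) should give the epoxy ketal F3; the pseudo-enantiomeric catalyst that gives the (5R,6S)-epoxide is chosen, and the material is enriched by crystallisation. The reagent (E)-2-(tributylstannyl)ethenyllithium F4, made from commercial (E)-1,2-bis(tributylstannyl)ethene and n-BuLi in THF at −78 °C, should add to the ketone anti to the epoxide to give the tertiary alcohol F5. Hydrolysis of the ketal (montmorillonite K10, CH2Cl2) should give the epoxy enone F6. SmI2 in THF/MeOH at −78 °C should open the α,β-epoxy ketone at the α-carbon to give the β-hydroxy ketone F7. Iododestannylation (I2, CH2Cl2, 0 °C) should then give 18.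

Step 11. The hindered α-quaternary aldehyde may react slowly, the β-hydroxy aldehyde may open by retro-aldol on the Lewis-acidic chromium salts, and divalent chromium may reduce the enone. The fallback sets out from 16 and comes back at 17. Ohira–Bestmann homologation (dimethyl (1-diazo-2-oxopropyl)phosphonate, K2CO3, MeOH, 0 °C) should give the terminal alkyne F8. Palladium-catalysed syn-hydrostannation (Bu3SnH, PdCl2(PPh3)2, THF, 0 °C) should give the (E)-vinylstannane F9, and I2 (CH2Cl2, 0 °C) should give 17.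

Step 20. Stannane 27 may be protodestannylated by its own acidic enol, homocoupling may compete, and the triene may isomerise on palladium. The fallback sets out from 18 and 26 and comes back at 28. Amine salt 26 is acylated with commercial (2E)-penta-2,4-dienoic acid (EDC·HCl, HOBt, N-methylmorpholine, DMF) to give the dienamide F10. A Heck reaction of 18 at the terminal CH2 of F10 (Pd(OAc)2, Ag2CO3, DMF, rt) should then give 28 without tin.

**Further compounds**
F1 | step 10 | (2E,4R)-N-(2,5-dimethoxyphenyl)-2,4-dimethyloct-2-enamide | CCCC[C@@H](C)/C=C(\C)C(=O)Nc1cc(OC)ccc1OC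
F2 | step 10 | (2E,4R)-N-(6,6-dimethoxy-3-oxocyclohexa-1,4-dien-1-yl)-2,4-dimethyloct-2-enamide | CCCC[C@@H](C)/C=C(\C)C(=O)NC1=CC(=O)C=CC1(OC)OC
F3 | step 10 | (2E,4R)-N-[(5R,6S)-5,6-epoxy-1,1-dimethoxy-4-oxocyclohex-2-en-2-yl]-2,4-dimethyloct-2-enamide (ring A numbering) | CCCC[C@@H](C)/C=C(\C)C(=O)NC1=CC(=O)[C@@H]2O[C@@H]2C1(OC)OC
F4 | step 10 | (E)-2-(tributylstannyl)ethenyllithium | [Li]/C=C/[Sn](CCCC)(CCCC)CCCC
F5 | step 10 | (2E,4R)-N-[(4R,5R,6S)-5,6-epoxy-4-hydroxy-1,1-dimethoxy-4-[(E)-2-(tributylstannyl)ethenyl]cyclohex-2-en-2-yl]-2,4-dimethyloct-2-enamide (ring A numbering, hydroxyl cis to the epoxide) | CCCC[C@@H](C)/C=C(\C)C(=O)NC1=C[C@@](O)(/C=C/[Sn](CCCC)(CCCC)CCCC)[C@@H]2O[C@@H]2C1(OC)OC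
F6 | step 10 | (2E,4R)-N-[(4R,5R,6S)-5,6-epoxy-4-hydroxy-1-oxo-4-[(E)-2-(tributylstannyl)ethenyl]cyclohex-2-en-2-yl]-2,4-dimethyloct-2-enamide (ring A numbering) | CCCC[C@@H](C)/C=C(\C)C(=O)NC1=C[C@@](O)(/C=C/[Sn](CCCC)(CCCC)CCCC)[C@@H]2O[C@@H]2C1=O
F7 | step 10 | (2E,4R)-N-[(3R,4R)-3,4-dihydroxy-6-oxo-3-[(E)-2-(tributylstannyl)ethenyl]cyclohex-1-en-1-yl]-2,4-dimethyloct-2-enamide | CCCC[C@@H](C)/C=C(\C)C(=O)NC1=C[C@@](O)(/C=C/[Sn](CCCC)(CCCC)CCCC)[C@H](O)CC1=O
F8 | step 11 | (2E,4R)-N-[(3R,4R)-3-{[tert-butyl(dimethyl)silyl]oxy}-3-ethynyl-4-hydroxy-6-oxocyclohex-1-en-1-yl]-2,4-dimethyloct-2-enamide | CCCC[C@@H](C)/C=C(\C)C(=O)NC1=C[C@@](O[Si](C)(C)C(C)(C)C)(C#C)[C@H](O)CC1=O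
F9 | step 11 | (2E,4R)-N-[(3R,4R)-3-{[tert-butyl(dimethyl)silyl]oxy}-4-hydroxy-6-oxo-3-[(E)-2-(tributylstannyl)ethenyl]cyclohex-1-en-1-yl]-2,4-dimethyloct-2-enamide | CCCC[C@@H](C)/C=C(\C)C(=O)NC1=C[C@@](O[Si](C)(C)C(C)(C)C)(/C=C/[Sn](CCCC)(CCCC)CCCC)[C@H](O)CC1=O
F10 | step 20 | (2E)-N-(2-hydroxy-5-oxocyclopent-1-en-1-yl)penta-2,4-dienamide | C=C/C=C/C(=O)NC1=C(O)CCC1=O
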